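**Retrosynthetic overview**
- The target is traced back, by O9 desilylation and 8-O-angeloylation, to a 7,8-dihydroxy-9-silyloxy germacranolide.
- Both rings of that lactone open to one acyclic, oxidised-farnesyl keto-aldehyde (C6 enal, C7 2-acylacrylate). The C6–C7 bond, which is the C1–C10 bond of farnesyl diphosphate cyclisation, is cut as a reductive cross-pinacol.
- Ring order: the ten-membered carbocycle forms first (C6–C7). The γ-lactone forms second (O6 onto C12, as in costunolide formation), in the same flask.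
- The keto-aldehyde comes from a C7 aldehyde, an acrylate α-anion and one double oxidation. The aldehyde comes from a Z-selective Wittig union of a geranyl acetate-derived C1–C6 ylide with a C7–C10 methyl ketone.
- The methyl ketone comes from a catalytic syn-aldol of TBSO-acetone with ethyl glyoxylate. This sets C8 and C9 and leaves O8 and O9 differentiated.

**Assumptions**
- The SMILES is taken literally: 1(10)Z,4E geometry, a cis-fused 12,6-lactone (H-6 and 7-OH on the same face), and 6S,7R,8S,9R.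
- Germacrane numbering (C1–C15) is used in the comments for all intermediates.

**Step 1**
Reactants: 1 geranyl acetate
Product: 2 (2E)-6-hydroxy-3-methylhex-2-en-1-yl acetate
Conditions: O3 (1.0 equiv), CH2Cl2–MeOH, −78 °C; then NaBH4, −78 → 0 °C
Reagents that add atoms: ozone, [O-][O+]=O
Why: Chemoselective ozonolysis with reductive work-up cleaves the electron-rich distal olefin faster than the acetoxy-deactivated allylic one, so the (E)-C4=C5 olefin is carried over intact.

**Step 2**
Reactants: 2 (2E)-6-hydroxy-3-methylhex-2-en-1-yl acetate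
Product: 3 (2E)-6-iodo-3-methylhex-2-en-1-yl acetate
Conditions: I2, PPh3, imidazole, CH2Cl2, 0 °C
Reagents that add atoms: iodine, II
Why: Appel-type (Garegg–Samuelsson) iodination of the unhindered primary alcohol proceeds by SN2 and does not touch the allylic acetate.

**Step 3**
Reactants: 3 (2E)-6-iodo-3-methylhex-2-en-1-yl acetate
Product: 4 [(4E)-6-acetoxy-4-methylhex-4-en-1-yl]triphenylphosphonium iodide
Conditions: PPh3, MeCN, reflux
Reagents that add atoms: triphenylphosphine, c1ccc(cc1)P(c1ccccc1)c1ccccc1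
Why: SN2 quaternisation of the primary iodide gives the phosphonium salt, and without Pd the allylic acetate is inert to PPh3.

**Step 4**
Reactants: 5 1-[(tert-butyldimethylsilyl)oxy]propan-2-one; 6 ethyl glyoxylate
Product: 7 ethyl (2S,3S)-3-[(tert-butyldimethylsilyl)oxy]-2-hydroxy-4-oxopentanoate
Conditions: O-tBu-D-threonine (20 mol %), NMP, 4 °C
Reagents that add atoms: none
Why: In this primary-amino-acid enamine-catalysed direct syn-aldol, the (Z)-enamine at the oxygenated carbon adds to the acid-activated glyoxylate, and the D-catalyst gives the D-threo pair, setting C8 and C9 with O9 silylated and O8 free.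

**Step 5**
Reactants: 7 ethyl (2S,3S)-3-[(tert-butyldimethylsilyl)oxy]-2-hydroxy-4-oxopentanoate
Product: 8 ethyl (2S,3S)-3-[(tert-butyldimethylsilyl)oxy]-4-oxo-2-[(triethylsilyl)oxy]pentanoate
Conditions: TESCl, imidazole, CH2Cl2, 0 °C
Reagents that add atoms: chlorotriethylsilane, CC[Si](Cl)(CC)CC
Why: Mild silylation blocks retro-aldol and gives O8 a group more labile than the TBS on O9, so the two oxygens can be released in sequence later.

**Step 6**
Reactants: 4 [(4E)-6-acetoxy-4-methylhex-4-en-1-yl]triphenylphosphonium iodide; 8 ethyl (2S,3S)-3-[(tert-butyldimethylsilyl)oxy]-4-oxo-2-[(triethylsilyl)oxy]pentanoate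
Product: 10 ethyl (2S,3R,4Z,8E)-10-acetoxy-3-[(tert-butyldimethylsilyl)oxy]-4,8-dimethyl-2-[(triethylsilyl)oxy]deca-4,8-dienoate, via phosphonium ylide 9 (not isolated)
Conditions: 4, KHMDS (0.98 equiv), THF, −78 → 0 °C; then 8, −78 → −20 °C
Reagents that add atoms: none
Why: A salt-free Wittig reaction of an unstabilised ylide with an α-oxygenated methyl ketone (Still-type Z-selective variant) places the ylide chain cis to the oxygenated carbon, which gives the 1(10)Z olefin, and fast addition at low temperature outruns enolisation at C9.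

**Step 7**
Reactants: 10 ethyl (2S,3R,4Z,8E)-10-acetoxy-3-[(tert-butyldimethylsilyl)oxy]-4,8-dimethyl-2-[(triethylsilyl)oxy]deca-4,8-dienoate
Product: 11 (2S,3R,4Z,8E)-3-[(tert-butyldimethylsilyl)oxy]-10-hydroxy-4,8-dimethyl-2-[(triethylsilyl)oxy]deca-4,8-dienal
Conditions: DIBAL-H (3.3 equiv), CH2Cl2, −78 °C; Rochelle salt
Reagents that add atoms: none
Why: In this DIBAL-H partial reduction the α-silyloxy ester stops at the stable aluminium hemiacetal (aldehyde on work-up), and the same reagent removes the acetate, so no separate deprotection is needed.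

**Step 8**
Reactants: 11 (2S,3R,4Z,8E)-3-[(tert-butyldimethylsilyl)oxy]-10-hydroxy-4,8-dimethyl-2-[(triethylsilyl)oxy]deca-4,8-dienal; 12 methyl propiolate
Product: 14 methyl (4R,5R,6Z,10E)-5-[(tert-butyldimethylsilyl)oxy]-3,12-dihydroxy-6,10-dimethyl-2-methylidene-4-[(triethylsilyl)oxy]dodeca-6,10-dienoate (both C3 epimers), via alpha-aluminoacrylate 13 (not isolated)
Conditions: 12 (3 equiv), DIBAL-H (3 equiv), HMPA, THF, 0 °C; then 11, 0 °C → rt
Reagents that add atoms: diisobutylaluminium hydride, CC(C)C[AlH]CC(C)C (its iBu2Al group is found only in 13)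
Why: Hydroalumination of the propiolate gives the α-metallated acrylate, whose 1,2-addition to the aldehyde gives the Baylis–Hillman-type adduct without amine base, so C8 does not epimerise, and the new C7 carbinol centre is erased in the next step.

**Step 9**
Reactants: 14 methyl (4R,5R,6Z,10E)-5-[(tert-butyldimethylsilyl)oxy]-3,12-dihydroxy-6,10-dimethyl-2-methylidene-4-[(triethylsilyl)oxy]dodeca-6,10-dienoate
Product: 15 methyl (4S,5R,6Z,10E)-5-[(tert-butyldimethylsilyl)oxy]-6,10-dimethyl-2-methylidene-3,12-dioxo-4-[(triethylsilyl)oxy]dodeca-6,10-dienoate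
Conditions: DMP (2.6 equiv), CH2Cl2, 0 °C → rt; short cold silica plug, used at once
Reagents that add atoms: none
Why: One Dess–Martin oxidation converts the primary allylic alcohol into the enal and the Baylis–Hillman carbinol into the 2-acylacrylate under neutral conditions that spare both silyl ethers and the Z-olefin.

**Step 10**
Reactants: 15 methyl (4S,5R,6Z,10E)-5-[(tert-butyldimethylsilyl)oxy]-6,10-dimethyl-2-methylidene-3,12-dioxo-4-[(triethylsilyl)oxy]dodeca-6,10-dienoate
Product: 18 (1(10)Z,4E,6S,7S,8S,9R)-9-[(tert-butyldimethylsilyl)oxy]-7,8-dihydroxygermacra-1(10),4,11(13)-trien-12,6-olide, via siloxyallylchromium species 16 (not isolated), via trisilylated lactone 17 (not isolated)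
Conditions: CrCl2 (6 equiv), Me3SiCl (3 equiv), DMF, 25 °C, 15 added over 12 h (final 2 mM); aq. work-up; then PPTS (cat.), MeOH, 0 °C
Reagents that add atoms: chlorotrimethylsilane, C[Si](C)(C)Cl (in 16 and 17 only); chromium(II) chloride, Cl[Cr]Cl (in 16 only)
Why: Proposed new method: Cr(II) reduces the doubly activated 2-acylacrylate well before the β,β-disubstituted enal, Me3SiCl traps the chelated enolate oxygen so that O7 lies cis to the ester, and a second Cr(II) captures the allyl radical as the (E)-γ-siloxyallylchromium(III) 16, which adds through C7 to the C6 aldehyde in a closed Zimmerman–Traxler chair (C5 equatorial with OSi in the E position gives the 6,7-relationship of the cis-fused lactone; A1,3 strain holds H-8 in the olefin plane and the aldehyde approaches anti to the C8–OTES bond in the Felkin–Anh sense with C9 and the tether on the attacking face, which gives the required C7 configuration next to 8S), after which the C6 alkoxide closes the lactone on the C12 ester and PPTS/MeOH removes only the TMS and TES groups; the closest known reaction types are the intermolecular Takai Cr(II)/R3SiCl cross-pinacol-type coupling of vinyl ketones with aldehydes and the Nozaki–Hiyama–Kishi macrocyclisation of 2-(bromomethyl)acrylates to germacranolides.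

**Step 11**
Reactants: 18 (1(10)Z,4E,6S,7S,8S,9R)-9-[(tert-butyldimethylsilyl)oxy]-7,8-dihydroxygermacra-1(10),4,11(13)-trien-12,6-olide; 19 angelic acid
Product: 21 (1(10)Z,4E,6S,7R,8S,9R)-8-angeloyloxy-9-[(tert-butyldimethylsilyl)oxy]-7-hydroxygermacra-1(10),4,11(13)-trien-12,6-olide, via mixed anhydride 20 (not isolated)
Conditions: 19, 2,4,6-Cl3C6H2COCl, Et3N, toluene, rt; then 18, 75 °C
Reagents that add atoms: 2,4,6-trichlorobenzoyl chloride, O=C(Cl)c1c(Cl)cc(Cl)cc1Cl (in 20 only)
Why: Yamaguchi-type mixed-anhydride esterification without DMAP transfers the angeloyl group without Z→E isomerisation to tiglate, and only the secondary 8-OH reacts because 7-OH is tertiary and O9 is silylated.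

**Step 12**
Reactants: 21 (1(10)Z,4E,6S,7R,8S,9R)-8-angeloyloxy-9-[(tert-butyldimethylsilyl)oxy]-7-hydroxygermacra-1(10),4,11(13)-trien-12,6-olide
Product: 22 (1(10)Z,4E,6S,7R,8S,9R)-8-angeloyloxy-7,9-dihydroxygermacra-1(10),4,11(13)-trien-12,6-olide (target)
Conditions: HF·pyridine, pyridine, THF, 0 °C → rt
Reagents that add atoms: none
Why: Buffered fluoride desilylation removes the allylic TBS ether under conditions too mild for transannular cyclisation, conjugate addition to the methylene lactone or angelate isomerisation.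

**Compound list**

| No. | Name | SMILES | Role |
|---|---|---|---|
| 1 | geranyl acetate | CC(C)=CCC/C(C)=C/COC(C)=O | starting material |
| 2 | (2E)-6-hydroxy-3-methylhex-2-en-1-yl acetate | OCCC/C(C)=C/COC(C)=O | intermediate |
| 3 | (2E)-6-iodo-3-methylhex-2-en-1-yl acetate | ICCC/C(C)=C/COC(C)=O | intermediate |
| 4 | [(4E)-6-acetoxy-4-methylhex-4-en-1-yl]triphenylphosphonium iodide | CC(=O)OC/C=C(\C)CCC[P+](c1ccccc1)(c1ccccc1)c1ccccc1.[I-] | intermediate |
| 5 | 1-[(tert-butyldimethylsilyl)oxy]propan-2-one | CC(=O)CO[Si](C)(C)C(C)(C)C | starting material |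
| 6 | ethyl glyoxylate | CCOC(=O)C=O | starting material |
| 7 | ethyl (2S,3S)-3-(TBSO)-2-hydroxy-4-oxopentanoate | CCOC(=O)[C@@H](O)[C@H](O[Si](C)(C)C(C)(C)C)C(C)=O | intermediate |
| 8 | ethyl (2S,3S)-3-(TBSO)-4-oxo-2-(TESO)pentanoate | CCOC(=O)[C@@H](O[Si](CC)(CC)CC)[C@H](O[Si](C)(C)C(C)(C)C)C(C)=O | intermediate |
| 9 | phosphonium ylide from 4 | CC(=O)OC/C=C(\C)CCC=P(c1ccccc1)(c1ccccc1)c1ccccc1 | intermediate (not isolated) |
| 10 | ethyl (2S,3R,4Z,8E)-10-acetoxy-3-(TBSO)-4,8-dimethyl-2-(TESO)deca-4,8-dienoate | CCOC(=O)[C@@H](O[Si](CC)(CC)CC)[C@H](O[Si](C)(C)C(C)(C)C)/C(C)=C\CC/C(C)=C/COC(C)=O | intermediate |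
| 11 | (2S,3R,4Z,8E)-3-(TBSO)-10-hydroxy-4,8-dimethyl-2-(TESO)deca-4,8-dienal | O=C[C@@H](O[Si](CC)(CC)CC)[C@H](O[Si](C)(C)C(C)(C)C)/C(C)=C\CC/C(C)=C/CO | intermediate |
| 12 | methyl propiolate | C#CC(=O)OC | starting material |
| 13 | [1-(methoxycarbonyl)vinyl]diisobutylaluminium | C=C(C(=O)OC)[Al](CC(C)C)CC(C)C | intermediate (not isolated) |
| 14 | methyl (4R,5R,6Z,10E)-5-(TBSO)-3,12-dihydroxy-6,10-dimethyl-2-methylidene-4-(TESO)dodeca-6,10-dienoate, C3 epimers | C=C(C(=O)OC)C(O)[C@@H](O[Si](CC)(CC)CC)[C@H](O[Si](C)(C)C(C)(C)C)/C(C)=C\CC/C(C)=C/CO | intermediate |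
| 15 | methyl (4S,5R,6Z,10E)-5-(TBSO)-6,10-dimethyl-2-methylidene-3,12-dioxo-4-(TESO)dodeca-6,10-dienoate | C=C(C(=O)OC)C(=O)[C@@H](O[Si](CC)(CC)CC)[C@H](O[Si](C)(C)C(C)(C)C)/C(C)=C\CC/C(C)=C/C=O | intermediate |
| 16 | (E)-γ-(trimethylsiloxy)allylchromium(III) dichloride (O7 cis to CO2Me, C8 cis to CH2Cr) | COC(=O)/C(C[Cr](Cl)Cl)=C(O[Si](C)(C)C)/[C@@H](O[Si](CC)(CC)CC)[C@H](O[Si](C)(C)C(C)(C)C)/C(C)=C\CC/C(C)=C/C=O | intermediate (not isolated) |
| 17 | (6S,7R,8S,9R)-9-(TBSO)-8-(TESO)-7-(TMSO)germacra-1(10)Z,4E,11(13)-trien-12,6-olide | C=C1C(=O)O[C@H]2/C=C(\C)CC/C=C(/C)[C@@H](O[Si](C)(C)C(C)(C)C)[C@H](O[Si](CC)(CC)CC)[C@@]12O[Si](C)(C)C | intermediate (not isolated) |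
| 18 | (6S,7S,8S,9R)-9-(TBSO)-7,8-dihydroxygermacra-1(10)Z,4E,11(13)-trien-12,6-olide | C=C1C(=O)O[C@H]2/C=C(\C)CC/C=C(/C)[C@@H](O[Si](C)(C)C(C)(C)C)[C@H](O)[C@@]12O | intermediate |
| 19 | angelic acid, (Z)-2-methylbut-2-enoic acid | C/C=C(/C)C(=O)O | starting material |
| 20 | angelic 2,4,6-trichlorobenzoic anhydride | C/C=C(/C)C(=O)OC(=O)c1c(Cl)cc(Cl)cc1Cl | intermediate (not isolated) |
| 21 | (6S,7R,8S,9R)-8-angeloyloxy-9-(TBSO)-7-hydroxygermacra-1(10)Z,4E,11(13)-trien-12,6-olide | C=C1C(=O)O[C@H]2/C=C(\C)CC/C=C(/C)[C@@H](O[Si](C)(C)C(C)(C)C)[C@H](OC(=O)/C(C)=C\C)[C@@]12O | intermediate |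
| 22 | (6S,7R,8S,9R)-8-angeloyloxy-7,9-dihydroxygermacra-1(10)Z,4E,11(13)-trien-12,6-olide | C=C1C(=O)O[C@H]2/C=C(\C)CC/C=C(/C)[C@@H](O)[C@H](OC(=O)/C(C)=C\C)[C@@]12O | target |

**Step count**
- Total steps: 12.
- Longest linear sequence: 10 (steps 1–3 and 6–12).

**Three steps most likely to fail**

**Step 10.** The 2-acylacrylate 15 may dimerise or be simply reduced. The push–pull allylchromium 16 may be too weak a nucleophile for a ten-membered closure. The facial selectivity is only modelled.

The fallback sets out from 11 and comes back at 18.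
- 11 is treated with 2-lithioallyl triethylsilyl ether (from the bromide and t-BuLi) to give the allylic alcohol F1.
- Dess–Martin oxidation gives the keto-aldehyde F2. This is a storable simple vinyl ketone inside the known scope of the Cr(II)/R3SiCl coupling, and its allylchromium carries no ester.
- CrCl2/Et3SiCl in DMF at high dilution closes the same C6–C7 bond to the ten-membered carbocycle F3.
- Brief PPTS/MeOH at −10 °C frees only the primary C12 alcohol and gives the 6,12-diol F4.
- MnO2 then takes C12 through aldehyde and lactol to the bis-TES lactone F5. Here C12 is oxidised after ring closure and the lactone is closed as a separate event.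
- PPTS/MeOH at room temperature gives 18.

**Step 6.** The Z:E ratio on an α-branched α-silyloxy ketone may be modest, and C9 may epimerise.

The fallback sets out from 4 and comes back at 11.
- Ylide 9 is made as before but is condensed with pyruvaldehyde dimethyl acetal. This ketone is the best-behaved Z-selective partner and has no stereocentre to lose. The product is the (Z)-acetal F6.
- Oxalic acid on wet silica releases the (Z)-enal F7, which is kept cold.
- The stereocentres are then made after the olefin by a Mukaiyama–Kobayashi asymmetric syn-aldol. The reagents are Sn(OTf)2, a proline-derived chiral diamine, Bu2Sn(OAc)2 and the trimethylsilyl ketene thioacetal of S-ethyl (triethylsilyloxy)thioacetate. The product is the syn-aldol thioester F8.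
- TBSOTf/2,6-lutidine gives the bis-silyl thioester F9.
- DIBAL-H at −78 °C reduces the thioester to the aldehyde and removes the acetate, giving 11.

**Step 11.** The 8-OH is flanked by a quaternary carbinol and the OTBS carbon. Heating may isomerise angelate to tiglate, or may move the lactone from O6 to O8.

The fallback sets out from 18 and comes back at 21.
- The angelate is built on the molecule instead of being transferred.
- DCC coupling with 2-[bis(2,2,2-trifluoroethoxy)phosphoryl]propanoic acid acylates hindered alcohols at room temperature through the phosphonoketene. It gives the phosphonopropionate F10.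
- A Still–Gennari olefination (KHMDS 2.1 equiv, 18-crown-6, THF, −78 °C, then acetaldehyde) creates the Z-olefin of the angelate and gives 21.

**Further compounds**
F1 | step 10 | allylic alcohol from 11 and 2-lithioallyl TES ether (C12 as CH2OTES, C7 epimers, C8/C9 as in 11) | C=C(CO[Si](CC)(CC)CC)C(O)[C@@H](O[Si](CC)(CC)CC)[C@H](O[Si](C)(C)C(C)(C)C)/C(C)=C\CC/C(C)=C/CO
F2 | step 10 | keto-aldehyde with C12 as CH2OTES | C=C(CO[Si](CC)(CC)CC)C(=O)[C@@H](O[Si](CC)(CC)CC)[C@H](O[Si](C)(C)C(C)(C)C)/C(C)=C\CC/C(C)=C/C=O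
F3 | step 10 | ten-membered carbocycle, 6-OH, 7,8,12-tris(TESO), 9-TBSO, germacra-1(10)Z,4E,11(13)-triene | O[C@H]1/C=C(\C)CC/C=C(/C)[C@@H](O[Si](C)(C)C(C)(C)C)[C@H](O[Si](CC)(CC)CC)[C@@]1(O[Si](CC)(CC)CC)C(=C)CO[Si](CC)(CC)CC
F4 | step 10 | 6,12-diol, 7,8-bis(TESO), 9-TBSO | O[C@H]1/C=C(\C)CC/C=C(/C)[C@@H](O[Si](C)(C)C(C)(C)C)[C@H](O[Si](CC)(CC)CC)[C@@]1(O[Si](CC)(CC)CC)C(=C)CO
F5 | step 10 | bis-TES lactone, 9-(TBSO)-7,8-bis(TESO)germacra-1(10)Z,4E,11(13)-trien-12,6-olide | C=C1C(=O)O[C@H]2/C=C(\C)CC/C=C(/C)[C@@H](O[Si](C)(C)C(C)(C)C)[C@H](O[Si](CC)(CC)CC)[C@@]12O[Si](CC)(CC)CC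
F6 | step 6 | (2E,6Z)-8,8-dimethoxy-3,7-dimethylocta-2,6-dien-1-yl acetate | COC(OC)/C(C)=C\CC/C(C)=C/COC(C)=O
F7 | step 6 | (2E,6Z)-3,7-dimethyl-8-oxoocta-2,6-dien-1-yl acetate | O=C/C(C)=C\CC/C(C)=C/COC(C)=O
F8 | step 6 | S-ethyl (4Z,8E)-10-acetoxy-3-hydroxy-4,8-dimethyl-2-(TESO)deca-4,8-dienethioate, syn, C8/C9 as in 10 | CCSC(=O)[C@@H](O[Si](CC)(CC)CC)[C@H](O)/C(C)=C\CC/C(C)=C/COC(C)=O
F9 | step 6 | S-ethyl (4Z,8E)-10-acetoxy-3-(TBSO)-4,8-dimethyl-2-(TESO)deca-4,8-dienethioate | CCSC(=O)[C@@H](O[Si](CC)(CC)CC)[C@H](O[Si](C)(C)C(C)(C)C)/C(C)=C\CC/C(C)=C/COC(C)=O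
F10 | step 11 | 8-O-{2-[bis(2,2,2-trifluoroethoxy)phosphoryl]propanoyl} derivative of 18 | C=C1C(=O)O[C@H]2/C=C(\C)CC/C=C(/C)[C@@H](O[Si](C)(C)C(C)(C)C)[C@H](OC(=O)C(C)P(=O)(OCC(F)(F)F)OCC(F)(F)F)[C@@]12O
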